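**Assumptions**
- Absinthin is the accessible endo, head-to-head Diels–Alder homodimer of cyclopentadiene **23**, and it cyclises to anabsinthin under acid.
- C1–H of the cyclopentadiene keeps its configuration through suprafacial [1,5]-H shifts.
- Only substrates, intermediates and the two skeletal starting materials (1 and 11) are numbered. Simple commercial reagents appear only in the "add atoms" lines.

**Retrosynthesis**
1. Anabsinthin ⇒ transannular hydroalkoxylation of the norbornene C=C of absinthin (24) by the B-ring 10-OH (THF ring formed last).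
2. 24 ⇒ endo, head-to-head Diels–Alder homodimerisation of the cyclopentadienyl guaianolide 23. Both units react on the face anti to the C10 carbinol.
3. 23 ⇐ C3 ketone reduction and dehydration ⇐ intramolecular Pauson–Khand reaction of the 1,8-enyne lactone 19, which closes the 7-ring and the cyclopentenone together.
4. 19 ⇐ trans conjugate addition and then trans-methylation on the γ-alkynyl butenolide 17, using the Grignard from bromide 10. C10 comes from Sharpless epoxidation. C6 comes from ketoreductase reduction of ynone 13.
5. Ring order: lactone, then 7-ring and cyclopentenone (Pauson–Khand), then cyclopentadiene, then norbornene (Diels–Alder), then THF.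

---

**Step 1**
Reactants: 1 α-methylene-γ-butyrolactone
Product: 2 2-methylenebutane-1,4-diol
Conditions: DIBAL-H (3 equiv), CH2Cl2, –78 → 0 °C
Reagents that add atoms: none (hydride only)
Why: Excess DIBAL-H reduces the lactone through the lactol to the diol (1,2-reduction, hydroalumination), and the exocyclic alkene survives.

**Step 2**
Reactants: 2
Product: 3 4-[(4-methoxybenzyl)oxy]-2-methylidenebutan-1-ol
Conditions: NaH (1.0 equiv), PMBCl (1.0 equiv), TBAI (cat.), THF/DMF, 0 °C
Reagents that add atoms: PMBCl, ClCc1ccc(OC)cc1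
Why: Statistical Williamson mono-etherification. The 4-O-PMB regioisomer is separated by chromatography (modest yield, recyclable diol).

**Step 3**
Reactants: 3
Product: 4 [(2S)-2-(2-PMBO-ethyl)oxiran-2-yl]methanol
Conditions: Ti(OiPr)4 (10 mol%), L-(+)-DET (12 mol%), TBHP, 3 Å MS, CH2Cl2, –20 °C
Reagents that add atoms: tert-butyl hydroperoxide, CC(C)(C)OO (supplies the epoxide O)
Why: Sharpless asymmetric epoxidation. This is the first stereocentre; the Ti–tartrate complex delivers O to one face of the 2-substituted allylic alcohol, and L-(+)-DET gives the S epoxide, which becomes C10.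

**Step 4**
Reactants: 4
Product: 5 (2S)-4-PMBO-2-methylbutane-1,2-diol
Conditions: LiEt3BH (3 equiv), THF, 0 °C
Reagents that add atoms: none (hydride only)
Why: Hydride opens the epoxide by SN2 at the unhindered CH2, giving the tertiary alcohol with the C–O bond at the stereocentre untouched (C10 retained).

**Step 5**
Reactants: 5
Product: 6 (2S)-2-hydroxy-4-PMBO-2-methylbutanal
Conditions: Dess–Martin periodinane, NaHCO3, CH2Cl2, 0 °C → rt
Reagents that add atoms: none
Why: Chemoselective oxidation of the primary alcohol (tertiary OH unaffected). The aldehyde has no α-H, so it cannot racemise, and it is used crude.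

**Step 6**
Reactants: 6
Product: 7 (3S)-5-PMBO-3-methylpent-1-en-3-ol
Conditions: Ph3P+CH3 Br–, KOtBu (3 equiv), THF, 0 °C
Reagents that add atoms: methylenetriphenylphosphorane, C=P(c1ccccc1)(c1ccccc1)c1ccccc1 (adds CH2, which becomes C2 of the vinyl group)
Why: Wittig methylenation converts the CHO carbon into the C1=C2 vinyl group; excess ylide covers the free OH.

**Step 7**
Reactants: 7
Product: 8 TES ether of 7
Conditions: TESOTf (1.5 equiv), 2,6-lutidine, CH2Cl2, –78 → 0 °C
Reagents that add atoms: triethylsilyl triflate, CC[Si](CC)(CC)OS(=O)(=O)C(F)(F)F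
Why: Silylation of the hindered tertiary alcohol, which is needed for the Grignard and Pauson–Khand steps.

**Step 8**
Reactants: 8
Product: 9 (3S)-3-methyl-3-(TESO)pent-4-en-1-ol
Conditions: DDQ, CH2Cl2/pH 7 buffer (18:1), 0 °C
Reagents that add atoms: none (PMB is removed)
Why: Oxidative PMB cleavage is orthogonal to the TES ether and the vinyl group.

**Step 9**
Reactants: 9
Product: 10 (3S)-1-bromo-3-methyl-3-(TESO)pent-4-ene (C8–C9–C10 unit)
Conditions: PPh3, CBr4, CH2Cl2, 0 °C
Reagents that add atoms: carbon tetrabromide, BrC(Br)(Br)Br (supplies Br)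
Why: Appel reaction, SN2 at a primary carbon, no stereocentre involved.

**Step 10**
Reactants: 11 ethyl 4-chloro-4-oxobutanoate (ethyl succinyl chloride)
Product: 12 ethyl 4-[methoxy(methyl)amino]-4-oxobutanoate
Conditions: MeNHOMe·HCl, pyridine, CH2Cl2, 0 °C
Reagents that add atoms: N,O-dimethylhydroxylamine, CONC (leaves the N(OMe)Me group)
Why: Acylation of the hydroxylamine gives the Weinreb amide, which will stop at the ketone stage.

**Step 11**
Reactants: 12
Product: 13 ethyl 4-oxohept-5-ynoate
Conditions: 1-propynylMgBr (1.1 equiv), THF, –78 → 0 °C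
Reagents that add atoms: 1-propynylmagnesium bromide, CC#C[Mg]Br (leaves propynyl)
Why: Chelation-controlled Weinreb ketone synthesis, so the ester is untouched and there is no over-addition.

**Step 12**
Reactants: 13
Product: 14 ethyl (4S)-4-hydroxyhept-5-ynoate
Conditions: ketoreductase (NADPH-dependent, S-selective KRED), NADP+ (1 mol%), iPrOH (10% v/v) for cofactor recycling, KPi pH 7, 30 °C
Reagents that add atoms: none (hydride from NADPH, recycled by iPrOH)
Why: Enzymatic ketone reduction. The KRED active site presents one enantioface of the ynone to NADPH, setting the propargylic C6 stereocentre in >98% ee.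

**Step 13**
Reactants: 14
Product: 15 (5S)-5-(prop-1-yn-1-yl)oxolan-2-one
Conditions: TsOH·H2O (5 mol%), toluene, 50 °C
Reagents that add atoms: none (EtOH is lost)
Why: Acid-catalysed γ-lactonisation through the 5-exo ring closure, with no change at C6.

**Step 14**
Reactants: 15
Product: 16 (5S)-3-(phenylselanyl)-5-(prop-1-yn-1-yl)oxolan-2-one (C3 epimer mixture)
Conditions: LDA (1.1 equiv), THF, –78 °C; then PhSeCl, –78 °C
Reagents that add atoms: benzeneselenenyl chloride, Cl[Se]c1ccccc1
Why: The kinetic lactone enolate is selenylated at C11. The C3 centre is destroyed in the next step, so the mixture does not matter.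

**Step 15**
Reactants: 16
Product: 17 (5S)-5-(prop-1-yn-1-yl)furan-2(5H)-one
Conditions: 30% H2O2 (5 equiv), pyridine, CH2Cl2, 0 °C
Reagents that add atoms: none (PhSeOH is lost)
Why: Selenoxide syn-elimination can only go toward C7, giving the butenolide (C7=C11) while the C6 stereocentre is retained.

**Step 16**
Reactants: 10 and 17
Product: 18 (4S,5S)-4-[(3S)-3-methyl-3-(TESO)pent-4-en-1-yl]-5-(prop-1-yn-1-yl)oxolan-2-one
Conditions: 10 + Mg, THF, 40 °C, to give RMgBr; then CuBr·SMe2 (1.1 equiv), TMSCl, THF, –78 °C; add 17; NH4Cl work-up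
Reagents that add atoms: none (the chain comes from 10; Mg, Cu and TMS are lost)
Why: Cuprate 1,4-addition to a γ-substituted butenolide occurs anti to the C6 substituent, setting C7 trans to C6. TMSCl speeds the addition and suppresses SN2′ attack and γ-deprotonation.

**Step 17**
Reactants: 18
Product: 19 (3S,4S,5S)-3-methyl-4-[(3S)-3-methyl-3-(TESO)pent-4-en-1-yl]-5-(prop-1-yn-1-yl)oxolan-2-one (all-trans enyne lactone)
Conditions: LDA (1.2 equiv), THF, –78 °C; MeI (3 equiv), –78 → –40 °C
Reagents that add atoms: iodomethane, CI
Why: Lactone enolate alkylation. The electrophile approaches anti to the adjacent C7 chain, giving the C11 methyl trans to C8.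

**Step 18**
Reactants: 19
Product: 20 10-O-TES-3-oxoguai-4-en-12,6-olide
Conditions: Co2(CO)8 (1.2 equiv), CH2Cl2, rt; then n-BuSMe (6 equiv), toluene, 80 °C
Reagents that add atoms: carbon monoxide from Co2(CO)8, [C-]#[O+] (becomes the C3 carbonyl)
Why: Intramolecular Pauson–Khand reaction of the 1,8-enyne. It forms C1–C5, C2–C3 and C3–C4 in one step, closing the 7-ring and the cyclopentenone with the methyl α to the C=O. The C1 stereocentre is set by alkene-face selection, controlled by the C10 quaternary centre and the trans-lactone.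

**Step 19**
Reactants: 20
Product: 21 3-hydroxy-10-O-TES-guai-4-en-12,6-olide (C3 epimers)
Conditions: NaBH4, CeCl3·7H2O, MeOH, –20 °C
Reagents that add atoms: none
Why: Luche 1,2-reduction of the enone C=O; the lactone and silyl ether are untouched, and the C3 centre is lost in the next step.

**Step 20**
Reactants: 21
Product: 22 10-O-TES-guaia-2,4-dien-12,6-olide (cyclopentadiene)
Conditions: Burgess reagent, benzene, 50 °C; product used cold and crude
Reagents that add atoms: none
Why: Burgess syn-dehydration of the allylic alcohol can only remove an H from C2, giving the conjugated cyclopentadiene regiospecifically.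

**Step 21**
Reactants: 22
Product: 23 10-hydroxyguaia-2,4-dien-12,6-olide (artabsin-type monomer)
Conditions: TBAF/AcOH (1:1), THF, 0 °C
Reagents that add atoms: none (H only)
Why: Buffered fluoride removes the tertiary TES ether without Cp-anion formation or epimerisation at C1.

**Step 22**
Reactants: 23 (2 molecules)
Product: 24 absinthin (norbornene dimer)
Conditions: neat or 3 M in toluene, 60 °C, sealed tube, argon, 3–7 d; minor isomers removed by HPLC
Reagents that add atoms: none
Why: [4+2] Diels–Alder homodimerisation. One cyclopentadiene acts as the diene (C2/C5 termini) and the other as the dienophile (C2=C3). Both partners react on the face anti to their C10 carbinol, and the endo orientation places the dienophile ring under the new alkene, giving the C2–C2′ and C3–C5′ bonds with four new stereocentres.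

**Step 23**
Reactants: 24
Product: 25 anabsinthin
Conditions: Ph3PAuCl (5 mol%), AgOTf (5 mol%), CH2Cl2, 25 °C
Reagents that add atoms: none
Why: Markovnikov intramolecular hydroalkoxylation of the strained trisubstituted norbornene C=C. The B-ring 10-OH sits syn to that alkene and adds to C4 from the exo face, forming the THF ring and the C4 stereocentre stereospecifically.

---

**Compound list**

| # | Name | SMILES | Role |
|---|---|---|---|
| 1 | α-Methylene-γ-butyrolactone | C=C1CCOC1=O | starting material |
| 2 | 2-Methylenebutane-1,4-diol | C=C(CO)CCO | intermediate |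
| 3 | 4-(PMBO)-2-methylenebutan-1-ol | C=C(CO)CCOCc1ccc(OC)cc1 | intermediate |
| 4 | (2S)-epoxy alcohol | OC[C@@]1(CCOCc2ccc(OC)cc2)CO1 | intermediate |
| 5 | (2S)-4-PMBO-2-methylbutane-1,2-diol | OC[C@@](C)(O)CCOCc1ccc(OC)cc1 | intermediate |
| 6 | (2S)-2-hydroxy-4-PMBO-2-methylbutanal | O=C[C@@](C)(O)CCOCc1ccc(OC)cc1 | intermediate |
| 7 | (3S)-5-PMBO-3-methylpent-1-en-3-ol | C=C[C@@](C)(O)CCOCc1ccc(OC)cc1 | intermediate |
| 8 | TES ether of 7 | C=C[C@@](C)(O[Si](CC)(CC)CC)CCOCc1ccc(OC)cc1 | intermediate |
| 9 | (3S)-3-methyl-3-(TESO)pent-4-en-1-ol | C=C[C@@](C)(O[Si](CC)(CC)CC)CCO | intermediate |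
| 10 | (3S)-1-bromo-3-methyl-3-(TESO)pent-4-ene | C=C[C@@](C)(O[Si](CC)(CC)CC)CCBr | intermediate |
| 11 | Ethyl succinyl chloride | CCOC(=O)CCC(=O)Cl | starting material |
| 12 | Weinreb amide | CCOC(=O)CCC(=O)N(C)OC | intermediate |
| 13 | Ethyl 4-oxohept-5-ynoate | CCOC(=O)CCC(=O)C#CC | intermediate |
| 14 | Ethyl (4S)-4-hydroxyhept-5-ynoate | CCOC(=O)CC[C@H](O)C#CC | intermediate |
| 15 | (5S)-5-(propynyl)oxolan-2-one | CC#C[C@@H]1CCC(=O)O1 | intermediate |
| 16 | (5S)-3-(PhSe)-5-(propynyl)oxolan-2-one | CC#C[C@@H]1CC([Se]c2ccccc2)C(=O)O1 | intermediate |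
| 17 | (5S)-5-(propynyl)furan-2(5H)-one | CC#C[C@@H]1C=CC(=O)O1 | intermediate |
| 18 | trans-4,5-disubstituted lactone | CC#C[C@H]1OC(=O)C[C@@H]1CC[C@](C)(O[Si](CC)(CC)CC)C=C | intermediate |
| 19 | all-trans enyne lactone | CC#C[C@H]1OC(=O)[C@@H](C)[C@@H]1CC[C@](C)(O[Si](CC)(CC)CC)C=C | intermediate |
| 20 | 10-O-TES-3-oxoguai-4-en-12,6-olide | CC1=C2[C@H]3OC(=O)[C@@H](C)[C@@H]3CC[C@](C)(O[Si](CC)(CC)CC)[C@@H]2CC1=O | intermediate |
| 21 | 3-Hydroxy analogue (C3 epimers) | CC1=C2[C@H]3OC(=O)[C@@H](C)[C@@H]3CC[C@](C)(O[Si](CC)(CC)CC)[C@@H]2CC1O | intermediate |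
| 22 | 10-O-TES cyclopentadiene | CC1=C2[C@H]3OC(=O)[C@@H](C)[C@@H]3CC[C@](C)(O[Si](CC)(CC)CC)[C@@H]2C=C1 | intermediate |
| 23 | 10-Hydroxyguaia-2,4-dien-12,6-olide (artabsin-type) | CC1=C2[C@H]3OC(=O)[C@@H](C)[C@@H]3CC[C@](C)(O)[C@@H]2C=C1 | intermediate |
| 24 | Absinthin | CC1=C2[C@H]3OC(=O)[C@@H](C)[C@@H]3CC[C@](C)(O)[C@@H]2[C@H]2[C@H]3C=C(C)[C@]4([C@@H]12)[C@H]5OC(=O)[C@@H](C)[C@@H]5CC[C@](C)(O)[C@H]34 | intermediate |
| 25 | Anabsinthin | CC1=C2[C@H]3OC(=O)[C@@H](C)[C@@H]3CC[C@](C)(O)[C@@H]2[C@H]2[C@H]3C[C@]4(C)O[C@@]5(C)CC[C@H]6[C@H](C)C(=O)O[C@@H]6[C@@]4([C@@H]35)[C@@H]12 | target |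

---

**Totals**
- Total steps: 23 (9 for the C8–C10 fragment, 6 for the butenolide, 8 after they join).
- Longest linear sequence: 17 steps (1 → 10, then steps 16–23).

**Three steps most likely to fail**
1. **Step 18 (Pauson–Khand, 7-ring closure and C1 stereochemistry).** The alkene is hindered by the adjacent quaternary centre and the ring is seven-membered.
   - Fallback: replace the cobalt carbonylation with a Negishi Cp2Zr (or Buchwald Cp2Ti) enyne bicyclisation followed by CO insertion. This goes through a metallacycle and separates the C–C bond formation from the CO insertion.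
2. **Step 22 (Diels–Alder dimerisation).** Sluggish reactivity, and regio/endo-exo mixtures are possible.
   - Fallback: link the two 10-OH groups of 23 with a temporary silaketal or diester tether and run an intramolecular Diels–Alder, which forces the head-to-head endo pairing.
3. **Steps 15–16 (γ-alkynyl butenolide: racemisation, SN2′, dr).** The doubly activated γ-H can racemise, and the cuprate could give SN2′ allene or low trans selectivity.
   - Fallback: reverse the order. Set C7 first by Cu-catalysed asymmetric 1,4-addition of the Grignard to the parent butenolide, methylate trans, then install the C6 propynyl group by Lewis-acid alkynylation of the C6 lactol acetate.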